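(The numbers of this flask were chosen freely; the flask was simulated.)

Slowness of addition is what sets these flasks apart: the same charges go in at once, in portions, or by a steady feed.

all flasks: Q 7.0 µM; time 2.0 min
- east: J 0.010 M (in portions, 5, over 1.5 min); E 0.0120 M; first portion at the start, last at 1.5 min
- south-west: J 0.010 M (fed, over 1.5 min); E 0.0120 M; all else is in the flask from the start; the feed brings no volume worth counting
- south-east: J 0.010 M; E 0.0120 M (fed, over 1.5 min); all else is in the flask from the start; the feed brings no volume worth counting
- north-east: J 0.010 M; E 0.0120 M; everything together at the start

    J + E + Q → Q + Z (k1 = 1.43 × 10⁷ M⁻² s⁻¹)
    Q → L (k2 = 0.0756 s⁻¹)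
    2 Q → Q2 (k3 = 20300 M⁻¹ s⁻¹)
    J + E → J.E (k4 = 11.0 M⁻¹ s⁻¹)

1. the best flask by share of Z in Z plus J.E; "all alike" if 1.5 percentage points covers them all (east / south-west / south-east / north-east / all alike)
2. share of Z in Z plus J.E at the end, east
3. share of Z in Z plus J.E at the end, south-west
4. share of Z in Z plus J.E at the end, south-east
5. share of Z in Z plus J.E at the end, north-east

Two chemists dispute this. The first divides the rate of the first step by that of the fourth: cJ and cE cancel, time drops out, and the selectivity factor S remains, the first constant times cQ over the fourth constant, which is 9.10 at the charged cQ. So the first chemist expects a share of Z of S/(1+S), or 90.1%, however J comes in. The second accepts the ratio but watches cQ: Q leaves the first step unchanged, its two losses involve Q by itself, and pairing by itself gives a first half-life of 3.52 s, far shorter than the feed of 90 s.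

My own reckoning joins the two. What arrives at a given moment splits as S/(1+S) of that moment, provided it reacts promptly. Adding that share up over the fall of cQ gives the catalyst's window, 17.0 s, the seconds of feed that the catalyst wins. Window over feed time gives 18.8% for south-west and for south-east. In east, the first portion, 20.0% of the charge, lands inside the window, and the next comes 22.5 s later, longer than the window, so I take that portion's share. In north-east, S starts at its full value and can only fall, so 90.1% is a ceiling.

The forecast, its own numbers and not mine, takes the second side: north-east best at 80%, then east 25%, south-east 20.5%, south-west 18.5%, since “the feeds leave most of the material to arrive after the catalyst is gone”.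

The flasks give 80.7% for north-east, 23.9% for east, 17.3% for south-east and 15.6% for south-west, so north-east is best, and the second chemist wins.

The first chemist's figure is approached as the feed shortens, but it is not reached: south-west fed over 0.150 min gives 61.7%, more than its 15.6% on the card and less than his 90.1%. On the card, the window figure stands 3.2 percentage points above south-west. Now take south-west with cQ charged at 1.7 × 10⁻⁶ M: S starts at 2.21, the window shrinks to 11.7 s, and window over feed time gives 13.0%. That flask gives 10.0%, with Z at 9.35% of the J charged.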